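## Retrosynthetic overview

1. The last step is hydrogenolysis of an undeca-O-benzyl ether. Before it, both pyran rings are opened at once by cutting C4–C4a and O1–C8a in the epigallocatechin-type unit (rings A', C', B') and the same two bonds in the epicatechin-type unit (rings A, C, B).
2. This twofold [3+3] annulation joins a biaryl bearing two O1–C2–C3–C4 arms (free C2–OH, O3 benzyl ether, C4 primary tosylate) with two 2-fluoro-4,6-bis(benzyloxy)phenylmagnesium units. Each unit is a ring A with nucleophilic C4a next to electrophilic C8a.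
3. Enabling feature: in the phloroglucinol-type rings A and A', the oxygens on C5 and C7 are ortho/para to C4a but meta to C8a. C4a can therefore carry the metal while a C8a–F bond stays open to attack by O1. The chain O1–C2–C3–C4 of ring C has the matching polarity, and both units share the same ring A and the same (2R,3R) centres, so one operation serves both.
4. All four stereocentres come from one double Evans syn-glycolate aldol addition to the biaryl dialdehyde. The C2–O and C3–O bonds are never broken afterwards, so syn becomes 2,3-cis.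
5. The B–B' bond comes from a Suzuki–Miyaura coupling of two brominated benzyloxybenzaldehydes. Ring order: the B–B' biaryl first, then rings C and C' closed together as rings A and A' are attached.

Key step: step 12

Assumption: the SMILES fixes the four sp3 centres (2R,3R in both units) but not the sense of the hindered B–B' axis. The two atropisomers are diastereomers from the aldol adduct onwards, would be separated by chromatography at the latest at the fully benzylated bis-flavan, and every SMILES below holds for either of them.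

## Route

Step 1
Reactants: 1 3,4-bis(benzyloxy)benzaldehyde
Product: 2 4,5-bis(benzyloxy)-2-bromobenzaldehyde
Conditions: Br2, NaOAc, AcOH, rt
Reagents that add atoms: bromine, BrBr
Why: Electrophilic aromatic bromination should go to C6, the position para to the 3-benzyloxy group and the least hindered activated site, while NaOAc takes up HBr so that the benzyl ethers survive.

Step 2
Reactants: 2 4,5-bis(benzyloxy)-2-bromobenzaldehyde
Product: 3 4,5-bis(benzyloxy)-2-(4,4,5,5-tetramethyl-1,3,2-dioxaborolan-2-yl)benzaldehyde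
Conditions: B2pin2, PdCl2(dppf), KOAc, 1,4-dioxane, 90 °C
Reagents that add atoms: bis(pinacolato)diboron, CC1(C)OB(OC1(C)C)B1OC(C)(C)C(C)(C)O1
Why: Miyaura borylation (oxidative addition of zerovalent palladium into C–Br, acetate-assisted transmetalation with B2pin2) tolerates the aldehyde and the benzyl ethers.

Step 3
Reactants: 4 3,4,5-trihydroxybenzaldehyde
Product: 5 3,4,5-tris(benzyloxy)benzaldehyde
Conditions: BnBr, K2CO3, DMF, 60 °C
Reagents that add atoms: benzyl bromide, BrCc1ccccc1
Why: Threefold Williamson ether synthesis of the phenoxides with benzyl bromide, with the aldehyde inert to K2CO3.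

Step 4
Reactants: 5 3,4,5-tris(benzyloxy)benzaldehyde
Product: 6 3,4,5-tris(benzyloxy)-2-bromobenzaldehyde
Conditions: NBS, DMF, 0 °C → rt, dark
Reagents that add atoms: N-bromosuccinimide, O=C1CCC(=O)N1Br
Why: Electrophilic aromatic bromination can only hit the two equivalent free positions C2 and C6, and ionic conditions in the dark avoid benzylic radical bromination.

Step 5
Reactants: 3 4,5-bis(benzyloxy)-2-(pinacolboryl)benzaldehyde; 6 3,4,5-tris(benzyloxy)-2-bromobenzaldehyde
Product: 7 4,4',5,5',6-pentakis(benzyloxy)biphenyl-2,2'-dicarbaldehyde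
Conditions: Pd(OAc)2, SPhos, K3PO4, toluene/H2O, 90 °C
Reagents that add atoms: none
Why: Suzuki–Miyaura coupling with the bulky, electron-rich ligand SPhos is a standard answer to triply ortho-substituted biaryls, leaves both formyl groups untouched and joins rings B and B'.

Step 6
Reactants: 8 (S)-4-benzyl-1,3-oxazolidin-2-one; 9 (benzyloxy)acetyl chloride
Product: 10 (S)-4-benzyl-3-[(benzyloxy)acetyl]-1,3-oxazolidin-2-one
Conditions: n-BuLi, THF, −78 °C; then 9, −78 → 0 °C
Reagents that add atoms: none
Why: N-Acylation of the oxazolidinone after deprotonation is the standard entry to Evans glycolate imides and does not touch the auxiliary stereocentre.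

Step 7
Reactants: 7 biaryl dialdehyde; 10 glycolate imide (2.4 equiv)
Product: 12 bis(syn-aldol) adduct of 7 bearing two auxiliary arms, via boron enolate 11 (not isolated)
Conditions: 10, Bu2BOTf, Et3N, CH2Cl2, −78 → 0 °C; 7, −78 → 0 °C; then pH 7 buffer, MeOH, H2O2
Reagents that add atoms: none
Why: Twofold Evans syn-glycolate aldol addition, in which the Z boron enolate 11 reacts through a Zimmerman–Traxler chair whose open face is fixed by the (S)-benzyl group of the auxiliary, so that reagent control sets the (1R,2S) syn pair in each arm, that is C2 and C3 of both flavan units.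

Step 8
Reactants: 12 bis(syn-aldol) adduct
Product: 13 biaryl with two (1R,2R)-2-(benzyloxy)-1,3-dihydroxypropyl arms
Conditions: LiBH4, MeOH (2 equiv), THF, 0 °C
Reagents that add atoms: none
Why: Reductive cleavage of the N-acyl oxazolidinones with LiBH4 gives the primary alcohols at C4 without touching the stereocentres or the benzyl ethers and returns the auxiliary.

Step 9
Reactants: 13 bis(1,3-diol)
Product: 14 bis(primary tosylate) with both benzylic hydroxyl groups free
Conditions: TsCl (2.2 equiv), pyridine, CH2Cl2, 0 °C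
Reagents that add atoms: p-toluenesulfonyl chloride, Cc1ccc(S(=O)(=O)Cl)cc1
Why: Selective sulfonylation, because the unhindered primary hydroxyl groups react much faster with TsCl than the secondary benzylic ones next to the biaryl axis.

Step 10
Reactants: 15 1,3,5-trifluorobenzene
Product: 16 1,3-bis(benzyloxy)-5-fluorobenzene
Conditions: BnOH (2.1 equiv), NaH, NMP, 0 → 90 °C
Reagents that add atoms: benzyl alcohol, OCc1ccccc1
Why: Twofold nucleophilic aromatic substitution (SNAr), in which each fluorine is activated inductively by the meta fluorines and the third substitution is the slowest, so that two equivalents of benzyloxide should stop at the monofluoride.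

Step 11
Reactants: 16 1,3-bis(benzyloxy)-5-fluorobenzene
Product: 17 1,5-bis(benzyloxy)-3-fluoro-2-iodobenzene
Conditions: NIS (1.0 equiv), MeCN, 0 °C → rt
Reagents that add atoms: N-iodosuccinimide, O=C1CCC(=O)N1I
Why: Electrophilic aromatic iodination should go ortho to one and para to the other benzyloxy group (next to fluorine) rather than into the crowded position between the two benzyloxy groups, and the two such sites are equivalent.

Step 12
Reactants: 14 bis(primary tosylate); 17 1,5-bis(benzyloxy)-3-fluoro-2-iodobenzene (4.4 equiv, of which 2 serve as base)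
Product: 20 undeca-O-benzyl degalloyl theasinensin F, via arylmagnesium iodide 18 (not isolated), via open-chain bis(fluoroaryl) dialkoxide 19 (not isolated)
Conditions: 17, Mg, LiCl, THF, −10 °C; then 14, Li2CuCl4 (10 mol %), THF, −10 → 20 °C; then KOt-Bu (1 M in t-BuOH), DMPU, 65 °C; aq NH4Cl
Reagents that add atoms: none
Why: Proposed new method: Grignard reagent 18 serves as a 1,2-dipole equivalent of ring A, since under copper catalysis its carbanionic C4a displaces the primary tosylate at C4 (SN2-type oxidative addition to an arylcuprate, then reductive elimination) to give 19, and once KOt-Bu in DMPU has handed the benzylic alkoxide O1 from magnesium to potassium, O1 adds to C8a and expels fluoride through a Meisenheimer adduct (SNAr), so that C4–C4a and O1–C8a of the epigallocatechin-type unit and of the epicatechin-type unit are made in one flask. The closest known reaction types are the Fouquet–Schlosser coupling of Grignard reagents with primary tosylates and the base-induced SNAr closure of 3-(2-fluoroaryl)propanols to chromans, which are merged here and run on two arms at once. Rings C and C' each close as six-membered rings by intramolecular addition–elimination of O1 at C8a (6-exo-trig with respect to the C8a–C8 double bond), whereas rings A and A' are brought in intact. No new stereocentre arises and no bond at C2 or C3 is broken, so the syn relation of the aldol step is carried with retention into the 2,3-cis (2R,3R) arrangement of both units. The step needs carbon–carbon coupling before any reaction of O1, which is secured by holding O1 as an unreactive magnesium alkoxide (no four-membered ether closure onto C4) and by keeping 18 at or below 20 °C (no loss of fluoride to an aryne) until C4 is consumed. It also needs O1 as the only nucleophile at C8a, which is secured by the benzyl group on O3 (no five-membered ring closure), by the bulk of tert-butoxide and by the meta placement of O5 and O7, which withdraw inductively from C8a without donating to it.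

Step 13
Reactants: 20 undeca-O-benzyl degalloyl theasinensin F
Product: 21 degalloyl theasinensin F
Conditions: H2 (1 atm), Pd(OH)2/C, THF/MeOH, rt; work-up under argon
Reagents that add atoms: none
Why: Catalytic hydrogenolysis should cleave all eleven benzyl ethers (nine aryl, two alkyl) under neutral conditions that leave the C2–O1 bonds, the stereocentres and the biaryl axis untouched.

## Compound list

1 | 3,4-bis(benzyloxy)benzaldehyde | O=Cc1ccc(OCc2ccccc2)c(OCc2ccccc2)c1 | starting material
2 | 4,5-bis(benzyloxy)-2-bromobenzaldehyde | O=Cc1cc(OCc2ccccc2)c(OCc2ccccc2)cc1Br | intermediate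
3 | 4,5-bis(benzyloxy)-2-(4,4,5,5-tetramethyl-1,3,2-dioxaborolan-2-yl)benzaldehyde | O=Cc1cc(OCc2ccccc2)c(OCc2ccccc2)cc1B1OC(C)(C)C(C)(C)O1 | intermediate
4 | 3,4,5-trihydroxybenzaldehyde | O=Cc1cc(O)c(O)c(O)c1 | starting material
5 | 3,4,5-tris(benzyloxy)benzaldehyde | O=Cc1cc(OCc2ccccc2)c(OCc2ccccc2)c(OCc2ccccc2)c1 | intermediate
6 | 3,4,5-tris(benzyloxy)-2-bromobenzaldehyde | O=Cc1cc(OCc2ccccc2)c(OCc2ccccc2)c(OCc2ccccc2)c1Br | intermediate
7 | 4,4',5,5',6-pentakis(benzyloxy)biphenyl-2,2'-dicarbaldehyde | O=Cc1cc(OCc2ccccc2)c(OCc2ccccc2)cc1-c1c(C=O)cc(OCc2ccccc2)c(OCc2ccccc2)c1OCc1ccccc1 | intermediate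
8 | (S)-4-benzyl-1,3-oxazolidin-2-one | O=C1N[C@@H](Cc2ccccc2)CO1 | starting material
9 | (benzyloxy)acetyl chloride | O=C(Cl)COCc1ccccc1 | starting material
10 | (S)-4-benzyl-3-[(benzyloxy)acetyl]-1,3-oxazolidin-2-one | O=C(COCc1ccccc1)N1[C@@H](Cc2ccccc2)COC1=O | intermediate
11 | (Z)-dibutylboron enolate of 10 | CCCCB(CCCC)O/C(=C\OCc1ccccc1)N1[C@@H](Cc2ccccc2)COC1=O | intermediate
12 | bis(syn-aldol) adduct: pentakis(benzyloxy)biphenyl with two (1R,2S)-2-(benzyloxy)-1-hydroxy-3-oxo-3-[(S)-4-benzyl-2-oxooxazolidin-3-yl]propyl arms at C2 and C2' | O[C@H](c1cc(OCc2ccccc2)c(OCc2ccccc2)cc1-c1c([C@@H](O)[C@H](OCc2ccccc2)C(=O)N2[C@@H](Cc3ccccc3)COC2=O)cc(OCc2ccccc2)c(OCc2ccccc2)c1OCc1ccccc1)[C@H](OCc1ccccc1)C(=O)N1[C@@H](Cc2ccccc2)COC1=O | intermediate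
13 | bis(1,3-diol): same biaryl with two (1R,2R)-2-(benzyloxy)-1,3-dihydroxypropyl arms | O[C@H](c1cc(OCc2ccccc2)c(OCc2ccccc2)cc1-c1c([C@@H](O)[C@H](OCc2ccccc2)CO)cc(OCc2ccccc2)c(OCc2ccccc2)c1OCc1ccccc1)[C@H](OCc1ccccc1)CO | intermediate
14 | bis(primary tosylate): same biaryl with two (1R,2R)-2-(benzyloxy)-1-hydroxy-3-(tosyloxy)propyl arms | O[C@H](c1cc(OCc2ccccc2)c(OCc2ccccc2)cc1-c1c([C@@H](O)[C@H](OCc2ccccc2)COS(=O)(=O)c2ccc(C)cc2)cc(OCc2ccccc2)c(OCc2ccccc2)c1OCc1ccccc1)[C@H](OCc1ccccc1)COS(=O)(=O)c1ccc(C)cc1 | intermediate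
15 | 1,3,5-trifluorobenzene | Fc1cc(F)cc(F)c1 | starting material
16 | 1,3-bis(benzyloxy)-5-fluorobenzene | Fc1cc(OCc2ccccc2)cc(OCc2ccccc2)c1 | intermediate
17 | 1,5-bis(benzyloxy)-3-fluoro-2-iodobenzene | Fc1cc(OCc2ccccc2)cc(OCc2ccccc2)c1I | intermediate
18 | [2,4-bis(benzyloxy)-6-fluorophenyl]magnesium iodide | Fc1cc(OCc2ccccc2)cc(OCc2ccccc2)c1[Mg]I | intermediate
19 | open-chain bis(fluoroaryl) adduct, present as its dialkoxide and drawn as the diol: two (1R,2R)-2-(benzyloxy)-3-[2,4-bis(benzyloxy)-6-fluorophenyl]-1-hydroxypropyl arms | O[C@H](c1cc(OCc2ccccc2)c(OCc2ccccc2)cc1-c1c([C@@H](O)[C@H](OCc2ccccc2)Cc2c(F)cc(OCc3ccccc3)cc2OCc2ccccc2)cc(OCc2ccccc2)c(OCc2ccccc2)c1OCc1ccccc1)[C@H](OCc1ccccc1)Cc1c(F)cc(OCc2ccccc2)cc1OCc1ccccc1 | intermediate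
20 | undeca-O-benzyl degalloyl theasinensin F, (2R,3R) in both flavan units | O(Cc1ccccc1)c1cc(OCc3ccccc3)c2c(c1)O[C@H](c1cc(OCc3ccccc3)c(OCc3ccccc3)cc1-c1c([C@H]3Oc4cc(OCc5ccccc5)cc(OCc5ccccc5)c4C[C@H]3OCc3ccccc3)cc(OCc3ccccc3)c(OCc3ccccc3)c1OCc1ccccc1)[C@H](OCc1ccccc1)C2 | intermediate
21 | degalloyl theasinensin F | Oc1cc(O)c2c(c1)O[C@H](c1cc(O)c(O)cc1-c1c([C@H]3Oc4cc(O)cc(O)c4C[C@H]3O)cc(O)c(O)c1O)[C@H](O)C2 | target

## Step count and risks

Total steps: 13. Longest linear sequence: 8 steps (1 → 2 → 3 → 7 → 12 → 13 → 14 → 20 → 21; the branch from 4 is equally long).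

**Steps most likely to fail**

**Step 12.**
- What may go wrong: substitution at the β-branched, β-oxygenated primary tosylate by a doubly ortho-substituted aryl nucleophile may be too slow. Decay of the Grignard reagent by loss of fluoride, or four-membered ether closure by O1, could then overtake it. The alkoxide may also stay bound to magnesium and fail to attack C8a.
- Fallback (known chemistry, from 13 back to 20): the C–C bond is made by carbonyl addition instead of alkylation, and the steps are separated. The primary hydroxyl groups of 13 would be oxidised selectively (TEMPO, PhI(OAc)2, CH2Cl2) to the bis(β-hydroxy aldehyde) F1. Iodide 17 would be turned by n-BuLi at −78 °C into 2,4-bis(benzyloxy)-6-fluorophenyllithium F2. An excess of F2 adds to the formyl groups at a temperature at which it does not lose LiF and gives the bis(1,3-diol) adduct F3, whose C4 epimers are of no consequence. KH in DMF would close both pyran rings by SNAr, since only O1 can reach C8a in a six-membered ring, to give the bis(flavan-4-ol) F4. Ionic reduction (Et3SiH, BF3·OEt2, CH2Cl2, −40 °C) would remove both C4 hydroxyl groups and return to 20.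

**Step 7.**
- What may go wrong: after the first addition the aldolate oxygen may add to the neighbouring formyl group across the biaryl (lactol formation) and slow the second addition. The crowded, axially chiral dialdehyde may also erode the facial selectivity of the auxiliary in the mismatched atropisomer.
- Fallback (from 7 back to 13): bond formation and stereocontrol are separated. The small lithium enolate of methyl (benzyloxy)acetate (LDA, THF, −78 °C) would give the stereorandom bis(aldol) ester F5. Dess–Martin periodinane would give the bis(α-benzyloxy-β-keto ester) F6. Noyori-type asymmetric transfer hydrogenation with dynamic kinetic resolution (RuCl[(S,S)-TsDPEN](p-cymene), HCO2H/Et3N), a reaction type known to give syn-α-alkoxy-β-hydroxy esters, would funnel all isomers into the bis(syn-hydroxy ester) F7. The sense of induction is the one expected from the usual aryl ketone model. LiBH4 would then reduce both esters to 13.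

**Step 5.**
- What may go wrong: protodeboronation of the ortho-formyl boronate and slow oxidative addition into the doubly ortho-substituted bromide may leave homocoupling and reduction as the main paths.
- Fallback (from 2, with 6, back to 7): a masked aldehyde and a zinc nucleophile replace the boronate. Aldehyde 2 would be protected (ethylene glycol, TsOH, toluene, reflux) as the bromoaryl dioxolane F8. Bromine–lithium exchange (n-BuLi, −78 °C) and ZnCl2 would give the arylzinc chloride F9. Negishi coupling with 6 (Pd(OAc)2, SPhos, THF, 60 °C) would give the biaryl mono-acetal F10, and aqueous HCl in THF would release 7.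

## Further compounds

F1 | step 12 | bis(β-hydroxy aldehyde): biaryl with two (1R,2S)-2-(benzyloxy)-1-hydroxy-3-oxopropyl arms | O[C@H](c1cc(OCc2ccccc2)c(OCc2ccccc2)cc1-c1c([C@@H](O)[C@H](OCc2ccccc2)C=O)cc(OCc2ccccc2)c(OCc2ccccc2)c1OCc1ccccc1)[C@H](OCc1ccccc1)C=O
F2 | step 12 | 2,4-bis(benzyloxy)-6-fluorophenyllithium | Fc1cc(OCc2ccccc2)cc(OCc2ccccc2)c1[Li]
F3 | step 12 | bis(1,3-diol) adduct, C4 epimers | O[C@H](c1cc(OCc2ccccc2)c(OCc2ccccc2)cc1-c1c([C@@H](O)[C@H](OCc2ccccc2)C(O)c2c(F)cc(OCc3ccccc3)cc2OCc2ccccc2)cc(OCc2ccccc2)c(OCc2ccccc2)c1OCc1ccccc1)[C@H](OCc1ccccc1)C(O)c1c(F)cc(OCc2ccccc2)cc1OCc1ccccc1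
F4 | step 12 | bis(flavan-4-ol), undeca-O-benzyl, C4 epimers | O(Cc1ccccc1)c1cc(OCc3ccccc3)c2c(c1)O[C@H](c1cc(OCc3ccccc3)c(OCc3ccccc3)cc1-c1c([C@H]3Oc4cc(OCc5ccccc5)cc(OCc5ccccc5)c4C(O)[C@H]3OCc3ccccc3)cc(OCc3ccccc3)c(OCc3ccccc3)c1OCc1ccccc1)[C@H](OCc1ccccc1)C2O
F5 | step 7 | stereorandom bis(aldol) methyl ester | OC(c1cc(OCc2ccccc2)c(OCc2ccccc2)cc1-c1c(C(O)C(OCc2ccccc2)C(=O)OC)cc(OCc2ccccc2)c(OCc2ccccc2)c1OCc1ccccc1)C(OCc1ccccc1)C(=O)OC
F6 | step 7 | bis(α-benzyloxy-β-keto ester) | O=C(c1cc(OCc2ccccc2)c(OCc2ccccc2)cc1-c1c(C(=O)C(OCc2ccccc2)C(=O)OC)cc(OCc2ccccc2)c(OCc2ccccc2)c1OCc1ccccc1)C(OCc1ccccc1)C(=O)OC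
F7 | step 7 | bis(syn-hydroxy ester), (2S,3R) in each arm | O[C@H](c1cc(OCc2ccccc2)c(OCc2ccccc2)cc1-c1c([C@@H](O)[C@H](OCc2ccccc2)C(=O)OC)cc(OCc2ccccc2)c(OCc2ccccc2)c1OCc1ccccc1)[C@H](OCc1ccccc1)C(=O)OC
F8 | step 5 | 2-[4,5-bis(benzyloxy)-2-bromophenyl]-1,3-dioxolane | Brc1cc(OCc2ccccc2)c(OCc2ccccc2)cc1C1OCCO1
F9 | step 5 | [4,5-bis(benzyloxy)-2-(1,3-dioxolan-2-yl)phenyl]zinc chloride | Cl[Zn]c1cc(OCc2ccccc2)c(OCc2ccccc2)cc1C1OCCO1
F10 | step 5 | biaryl mono-acetal of 7 | O=Cc1cc(OCc2ccccc2)c(OCc2ccccc2)c(OCc2ccccc2)c1-c1cc(OCc2ccccc2)c(OCc2ccccc2)cc1C1OCCO1
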